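At the very start of the midnight flask none of the gas phase is in solution, so watch how soon the target starts to climb; that flask is the one asked about, and the dawn run differs from it in its substrate charge.

| setting | midnight | dawn | flask |
|---|---|---|---|
| substrate | 0.050 M | 0.034 M | 0.050 M |
| gas phase | 5.6 mM (held) | 5.6 mM (held) | 5.6 mM (held) |
| catalyst | 3.1 mM | 3.1 mM | 3.1 mM |
| temperature | 25 °C | 25 °C | 25 °C |
| remark | the very flask that is asked about, followed so far | run made earlier |  |
| time |  |  | 3.0 h |

| run | time / min | target / % |
|---|---|---|
| midnight | 6.00 | 11.1 |
| midnight | 15.0 | 26.9 |
| midnight | 30.0 | 49.3 |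
| midnight | 50.0 | 61.4 |
| midnight | 60.0 | 61.5 |
| midnight | 80.0 | 62.0 |
| midnight | 120 | 61.9 |
| dawn | 2.50 | 5.3 |
| dawn | 5.00 | 12.5 |
| dawn | 6.00 | 14.5 |
| dawn | 10.0 | 25.3 |
| dawn | 12.0 | 30.8 |
| dawn | 15.0 | 37.8 |

(standard deviation of a reading: 0.3 percentage points)

- target that was removed still counts
- the earlier runs were read with a standard deviation of 0.3 percentage points
- at the start none of the gas phase is in solution
- the earlier runs do not show what temperature does; that part of a forecast is a guess
- additions bring no volume worth counting

- oak: at 3.0 h take out 90% of the target then present, then wait 6.0 h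
- alder: change nothing and wait 6.0 h more
- cedar: at 3.0 h raise the temperature by 10 K, then wait 6.0 h
- elm: at 3.0 h add catalyst, 100% of the amount charged, then wait 6.0 h

* target, in percent of the substrate first charged, at 3.0 h
* what to do for the largest gain in target; "none" if nothing gains more than 2 percentage points (oak / alder / cedar / elm / none)
* target present, with what was taken out counted in, in percent of the substrate first charged, after alder
* target present, with what was taken out counted in, in percent of the substrate first charged, after cedar

Once the climb is under way, take the target in absolute terms, between the same two times in each run where you can: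

midnight: (26.9% − 11.1%) × 0.050 M / (15.0 min − 6.00 min) = 0.878 mM min⁻¹

dawn: (37.8% − 14.5%) × 0.034 M / (15.0 min − 6.00 min) = 0.880 mM min⁻¹

Carry this number: the supply rate, the target made per minute in the straight stretch. The two runs match despite their different substrate, so the rate is zero order in substrate. My reading is that [dissolved gas] sets it, with the crossing of the gas phase as the rate-limiting step.

The supply rate also tells you when to look at the midnight flask, taking its last reading as the plateau:

t = 0.5 × 61.9% × 0.050 M / 0.878 mM min⁻¹ = 17.6 min

That is when the target should stand at the middle of its plateau.

Then the straight line ends. Between 30.0 min and 50.0 min the midnight flask gains only 0.302 mM min⁻¹, and up to 120 min it stays between 61.4% and 62.0%. I read this as substrate running out, with the other 38.1% leaving by some unseen way. So I commit to the plateau at 3.0 h and to no option gaining.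

The forecast gives 61.8%, 61.8% after alder and 62% after cedar, but it names elm as best, holding that the “catalyst most likely dies after a fixed turnover count”. On that choice it differs from my reading.

The simulation gives 61.9% at 3.0 h, 61.9% after alder and 61.9% after cedar; the best choice is none, with elm gaining 0 percentage points.

    substrate + target → side product (k = 0.260 M⁻¹ min⁻¹, Ea = 59.0 kJ mol⁻¹)
    2 substrate → homo dimer (k = 0.350 M⁻¹ min⁻¹, Ea = 55.0 kJ mol⁻¹)
    gas phase ⇌ dissolved gas, rate k3*(csat - [dissolved gas]) (kL = 0.210 min⁻¹)
    substrate + dissolved gas + catalyst → catalyst + target (k = 17000 M⁻² min⁻¹, Ea = 37.0 kJ mol⁻¹)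
    substrate + catalyst ⇌ idle complex, settled at all times (K = 11.0 M⁻¹, ΔH = −33.0 kJ mol⁻¹)
    (constants at 25 °C)

At 19.3 min in this flask, dissolved gas is made 1.06 times faster than it is used, and the target step reaches the midpoint of its turnover at 17.5 min, beside the 17.6 min reckoned from 0.878 mM min⁻¹. The neighbour flask with 7.8 × 10⁻⁴ M of catalyst ends with 51.3% of target, less than the 61.9% of this flask, and at 180 min its substrate stands at 0%.

Readings and results were generated by integration with constants of no real substance; scatter was added.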